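**Retrosynthetic overview**

1. Target 24 comes from the protected macrocycle 22 by unmasking C13 (dioxolane) and C6 (silyl ether) and oxidising C6.
2. 22 is opened at C10–C11 and O–C8 in one retrosynthetic move to the open-chain dialdehyde 20. Forward, a carbene-catalysed acyloin macrocyclisation (C10–C11) is followed in the same flask by transannular oxa-Michael addition (O–C8).
3. Enabling feature: in the oxolan-3-one ring (O, C8, C9, C10, C11) the ketone C10 has an α-oxygenated carbon (C11, acyloin retron) and a β-oxygenated carbon (C8, oxa-Michael retron). C10–C11 is also a bond of the 14-membered carbocycle C1–C14, so one acyl-anion event at C10 can close both rings.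
4. 20 is assembled by (Z)-selective Still–Gennari olefination (C3=C4) of aldehyde acid 4 with phosphonate 13. 4 (C13, C14, C1, C2, C3 and isopropenyl) comes from (S)-carvone by excision of one ring carbon; 13 (C4–C10) from (S)-epichlorohydrin and (Z)-3-iodobut-2-en-1-ol; C11–C12 from Meldrum's acid.
5. Ring order: no ring until step 14; then the 14-membered carbocycle first and the oxolan-3-one second, in one operation.

Key step: step 14

Remark (numbering): target numbering is used for all intermediates. Ring carbons are C1–C14; C1 bears the isopropenyl group, C4 the CO2Me group, C8 the methyl group; the ketones are C6, C10 and C13; the ring oxygen links C8 and C11.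
Remark (chemistry): the C6 carbinol carried from step 5 to step 15 is a temporary stereocenter of arbitrary configuration and is erased in step 16. Aldehyde acid 4 is drawn open-chain although it may equilibrate with its cyclic pseudo-acid.

**Route**

Step 1
Reactants: 1 (S)-(+)-carvone
Product: 2 (1S,4S,6S)-1-methyl-4-(prop-1-en-2-yl)-7-oxabicyclo[4.1.0]heptan-2-one
Conditions: H2O2 (30% aq.), NaOH (cat.), MeOH, 0 °C
Reagents that add atoms: hydrogen peroxide OO
Why: Weitz–Scheffer nucleophilic epoxidation touches only the enone (the isopropenyl alkene is inert to hydroperoxide anion) and occurs anti to the ring substituent, so one diastereomer with two temporary stereocenters should form.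

Step 2
Reactants: 2 carvone epoxide
Product: 4 (S)-5-oxo-3-(prop-1-en-2-yl)pentanoic acid, via diol 3 (not isolated)
Conditions: H2SO4 (1 M aq.), THF, 25 °C; then NaIO4 (2.5 equiv), 0 → 25 °C
Reagents that add atoms: water O; sodium periodate [Na+].[O-]I(=O)(=O)=O
Why: acid-catalysed epoxide hydrolysis followed by two periodate (Malaprade-type) cleavages, of the glycol and of the α-ketol, excises the methyl-bearing ring carbon as acetic acid and leaves the untouched stereocenter (future C1) between a CHO arm (future C2–C3) and a CO2H arm (future C14–C13).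

Step 3
Reactants: 5 but-2-yn-1-ol
Product: 6 (Z)-3-iodobut-2-en-1-ol
Conditions: NaAlH2(OCH2CH2OCH3)2, THF, 0 → 25 °C; then I2, −78 °C
Reagents that add atoms: iodine II
Why: hydroxyl-directed trans-hydroalumination of the propargylic alcohol puts aluminium at C3 cis to CH2OH, and iodinolysis with retention should give the Z iodide that later fixes the Z geometry of C8=C9.

Step 4
Reactants: 6 (Z)-3-iodobut-2-en-1-ol
Product: 7 (Z)-tert-butyl[(3-iodobut-2-en-1-yl)oxy]dimethylsilane
Conditions: t-BuMe2SiCl, imidazole, DMF, 25 °C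
Reagents that add atoms: tert-butyldimethylsilyl chloride CC(C)(C)[Si](C)(C)Cl
Why: standard silylation of the primary allylic alcohol (future O10).

Step 5
Reactants: 7 silyl ether of the iodide; 8 (S)-epichlorohydrin
Product: 10 (2S,4Z)-6-[(tert-butyldimethylsilyl)oxy]-1-chloro-4-methylhex-4-en-2-ol, via alkenylmagnesium chloride 9 (not isolated)
Conditions: i-PrMgCl·LiCl, THF, −20 °C; then CuI (10 mol%), 8, −40 → 0 °C
Reagents that add atoms: none
Why: iodine–magnesium exchange keeps the alkene geometry and copper-catalysed SN2 opening of the epoxide at its CH2 terminus (future C7) should give the chlorohydrin; the stereocenter of 8 is not touched and becomes the temporary C6 carbinol.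

Step 6
Reactants: 10 chlorohydrin
Product: 11 (2S,4Z)-2,6-bis[(tert-butyldimethylsilyl)oxy]-1-chloro-4-methylhex-4-ene
Conditions: t-BuMe2SiCl, imidazole, DMF, 40 °C
Reagents that add atoms: tert-butyldimethylsilyl chloride CC(C)(C)[Si](C)(C)Cl
Why: standard silylation; the secondary silyl ether masks the future C6 ketone.

Step 7
Reactants: 11 bis-silyl chloride; 12 methyl 2-[bis(2,2,2-trifluoroethoxy)phosphoryl]acetate
Product: 13 methyl (4S,6Z)-2-[bis(2,2,2-trifluoroethoxy)phosphoryl]-4,8-bis[(tert-butyldimethylsilyl)oxy]-6-methyloct-6-enoate (both epimers at the phosphonate carbon)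
Conditions: NaH, DMSO, 25 °C; then 11, NaI (20 mol%), 60 °C
Reagents that add atoms: none
Why: C-alkylation (SN2 with in situ Finkelstein activation) of the sodium salt of the phosphonoacetate installs C4 with its ester and the olefination handle; the new C4 center is not controlled and is destroyed in step 8.

Step 8
Reactants: 4 aldehyde acid; 13 phosphonate
Product: 14 (3S,5Z,8S,10Z)-8,12-bis[(tert-butyldimethylsilyl)oxy]-6-(methoxycarbonyl)-10-methyl-3-(prop-1-en-2-yl)dodeca-5,10-dienoic acid
Conditions: KN(SiMe3)2 (2.3 equiv), 18-crown-6, THF, −78 °C; HCl (1 M) work-up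
Reagents that add atoms: none
Why: Still–Gennari variant of the Horner–Wadsworth–Emmons olefination; the electron-poor trifluoroethyl phosphonate under dissociating conditions eliminates from the kinetic adduct and should place CO2Me cis to C2, i.e. the (Z)-C3=C4 enoate of the target, with the carboxylate of 4 as a spectator.

Step 9
Reactants: 14 seco acid
Product: 16 S-ethyl (5S,7Z,10S,12Z)-10,14-bis[(tert-butyldimethylsilyl)oxy]-8-(methoxycarbonyl)-12-methyl-3-oxo-5-(prop-1-en-2-yl)tetradeca-7,12-dienethioate, via acyl Meldrum's acid 15 (not isolated)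
Conditions: Meldrum's acid, DCC, DMAP, CH2Cl2, 0 → 25 °C; then EtSH, benzene, 80 °C
Reagents that add atoms: Meldrum's acid CC1(C)OC(=O)CC(=O)O1; ethanethiol CCS
Why: DCC/DMAP C-acylation of Meldrum's acid and thermal thiolysis through the acylketene (loss of acetone and CO2) should give the β-keto thioester under non-basic conditions that do not isomerise the (Z)-enoate; this adds C12 and C11.

Step 10
Reactants: 16 β-keto thioester
Product: 17 C13 ethylene ketal (1,3-dioxolane) of 16
Conditions: (Me3SiOCH2)2, Me3SiOTf (5 mol%), CH2Cl2, −78 → −20 °C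
Reagents that add atoms: 1,2-bis(trimethylsilyloxy)ethane C[Si](C)(C)OCCO[Si](C)(C)C
Why: ketalisation under aprotic silyl-transfer conditions masks the C13 ketone so that C11 can later be a free aldehyde rather than an enolised β-keto aldehyde; the thioester, the ester and the silyl ethers should survive.

Step 11
Reactants: 17 ketal thioester
Product: 18 C11 aldehyde (C13 dioxolane, O6 and O10 silyl ethers)
Conditions: i-Bu2AlH (1.2 equiv), CH2Cl2, −78 °C; aq. KNaC4H4O6 work-up
Reagents that add atoms: none
Why: partial reduction of the thioester (the hemithioacetal aluminate is stable at −78 °C) should give the C11 aldehyde while the less electrophilic conjugated methyl ester is left alone.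

Step 12
Reactants: 18 aldehyde
Product: 19 C10 allylic alcohol of 18 (O6 silyl ether retained)
Conditions: HF·pyridine, pyridine, THF, 0 °C
Reagents that add atoms: none
Why: the primary allylic silyl ether is cleaved much faster than the hindered secondary one under buffered fluoride conditions that tolerate the aldehyde and the dioxolane.

Step 13
Reactants: 19 hydroxy aldehyde
Product: 20 open-chain dialdehyde, (1S,3Z,6S,8Z): (Z)-enal at C10, saturated aldehyde at C11
Conditions: MnO2 (activated, excess), CH2Cl2, 25 °C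
Reagents that add atoms: none
Why: MnO2 oxidises only the allylic alcohol, without Z/E isomerisation, to give the (Z)-enal next to the untouched saturated aldehyde.

Step 14
Reactants: 20 open-chain dialdehyde
Product: 22 protected macrocyclic oxolan-3-one, (1S,3Z,6R,8R,11R): target skeleton with C6 as silyl-protected carbinol and C13 as dioxolane, via macrocyclic hydroxy enone 21 (not isolated)
Conditions: (5aS,10bR)- or (5aR,10bS)-2-(pentafluorophenyl)-5a,10b-dihydro-4H,6H-indeno[2,1-b][1,2,4]triazolo[4,3-d][1,4]oxazin-2-ium tetrafluoroborate (20 mol%; the antipode that gives Si-face attack at C11), i-Pr2NEt (20 mol%), toluene, 0.002 M, syringe-pump addition of 20, 25 °C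
Reagents that add atoms: none
Why: Proposed new method: the carbene freed from the triazolium salt adds to the enal carbonyl C10 and, after proton transfer, the C10 acyl-anion equivalent attacks the tethered aldehyde C11 (14-exo-trig, closes the C1–C14 carbocycle); loss of the carbene gives the α'-hydroxy enone 21, whose C11 hydroxyl then adds to C8 of the C8=C9–C10=O enone under Brønsted-base catalysis by the same carbene (5-endo-trig oxa-Michael, closes the oxolan-3-one). The closest known reaction types are carbene-catalysed intramolecular crossed acyloin (benzoin) cyclisations to five- and six-membered rings, the use of enals as acyl donors with electron-poor triazolium catalysts, and carbene-catalysed oxa-Michael additions; their use at 14-membered ring size and in tandem is the untested element. C11 is set by the catalyst, whose antipode is chosen so that C10 adds to the Si face of C11=O (11R), the remote C1 center acting as a spectator. C8 is set by relay from C11: in the envelope transition state of the 5-endo closure C12 should sit pseudo-equatorial and anti to the C8 substituent that is cis to C10, which the Z geometry of C8=C9 fixes as C7, so the methyl ends cis and C7 trans to C12 (8R). The step needs the enal and not the alkanal to end as the ketone (all acyloin isomers interconvert by retro-benzoin and only the conjugated isomer 21 is drained by the oxa-Michael step), acyl-anion rather than homoenolate reactivity (C8 is fully substituted, so β-attack is blocked), and ring closure rather than oligomerisation (high dilution and slow addition).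

Step 15
Reactants: 22 protected macrocycle
Product: 23 (1S,3Z,6R,8R,11R)-6-hydroxy precursor: the target with a secondary alcohol at C6 in place of the ketone
Conditions: HCl (1 M aq.), THF, 25 °C
Reagents that add atoms: water O
Why: aqueous acid hydrolyses the dioxolane (C13 ketone) and the secondary silyl ether (C6 carbinol); no base is present, so C11 (α to C10) and the β-alkoxy ketone units should not epimerise or open.

Step 16
Reactants: 23 6-hydroxy precursor
Product: 24 target, (1S,3Z,8R,11R)
Conditions: Dess–Martin periodinane, CH2Cl2, 0 → 25 °C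
Reagents that add atoms: none
Why: Dess–Martin oxidation of the only carbinol gives the C6 ketone under neutral conditions that should leave the β,γ-unsaturated C3=C4 ester unconjugated and the C8 and C11 centers untouched.

**Compound list**

1 | (S)-(+)-carvone | CC(=C)[C@H]1CC=C(C)C(=O)C1 | starting material
2 | (1S,4S,6S)-1-methyl-4-(prop-1-en-2-yl)-7-oxabicyclo[4.1.0]heptan-2-one | CC(=C)[C@H]1C[C@@H]2O[C@]2(C)C(=O)C1 | intermediate
3 | (2S,3R,5S)-2,3-dihydroxy-2-methyl-5-(prop-1-en-2-yl)cyclohexan-1-one | CC(=C)[C@H]1C[C@@H](O)[C@](C)(O)C(=O)C1 | intermediate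
4 | (S)-5-oxo-3-(prop-1-en-2-yl)pentanoic acid | CC(=C)[C@H](CC(=O)O)CC=O | intermediate
5 | but-2-yn-1-ol | CC#CCO | starting material
6 | (Z)-3-iodobut-2-en-1-ol | C/C(I)=C/CO | intermediate
7 | (Z)-tert-butyl[(3-iodobut-2-en-1-yl)oxy]dimethylsilane | C/C(I)=C/CO[Si](C)(C)C(C)(C)C | intermediate
8 | (S)-epichlorohydrin | ClC[C@@H]1CO1 | starting material
9 | (Z)-{4-[(tert-butyldimethylsilyl)oxy]but-2-en-2-yl}magnesium chloride | C/C([Mg]Cl)=C/CO[Si](C)(C)C(C)(C)C | intermediate
10 | (2S,4Z)-6-[(tert-butyldimethylsilyl)oxy]-1-chloro-4-methylhex-4-en-2-ol | ClC[C@@H](O)C/C(C)=C\CO[Si](C)(C)C(C)(C)C | intermediate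
11 | (2S,4Z)-2,6-bis[(tert-butyldimethylsilyl)oxy]-1-chloro-4-methylhex-4-ene | ClC[C@@H](O[Si](C)(C)C(C)(C)C)C/C(C)=C\CO[Si](C)(C)C(C)(C)C | intermediate
12 | methyl 2-[bis(2,2,2-trifluoroethoxy)phosphoryl]acetate | COC(=O)CP(=O)(OCC(F)(F)F)OCC(F)(F)F | starting material
13 | methyl (4S,6Z)-2-[bis(2,2,2-trifluoroethoxy)phosphoryl]-4,8-bis[(tert-butyldimethylsilyl)oxy]-6-methyloct-6-enoate, epimers at C2 | COC(=O)C(C[C@@H](O[Si](C)(C)C(C)(C)C)C/C(C)=C\CO[Si](C)(C)C(C)(C)C)P(=O)(OCC(F)(F)F)OCC(F)(F)F | intermediate
14 | (3S,5Z,8S,10Z)-8,12-bis[(tert-butyldimethylsilyl)oxy]-6-(methoxycarbonyl)-10-methyl-3-(prop-1-en-2-yl)dodeca-5,10-dienoic acid | CC(=C)[C@H](CC(=O)O)C/C=C(\C(=O)OC)C[C@@H](O[Si](C)(C)C(C)(C)C)C/C(C)=C\CO[Si](C)(C)C(C)(C)C | intermediate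
15 | acyl Meldrum's acid of 14 (5-acyl-2,2-dimethyl-1,3-dioxane-4,6-dione) | CC(=C)[C@H](CC(=O)C1C(=O)OC(C)(C)OC1=O)C/C=C(\C(=O)OC)C[C@@H](O[Si](C)(C)C(C)(C)C)C/C(C)=C\CO[Si](C)(C)C(C)(C)C | intermediate
16 | S-ethyl (5S,7Z,10S,12Z)-10,14-bis[(tert-butyldimethylsilyl)oxy]-8-(methoxycarbonyl)-12-methyl-3-oxo-5-(prop-1-en-2-yl)tetradeca-7,12-dienethioate | CC(=C)[C@H](CC(=O)CC(=O)SCC)C/C=C(\C(=O)OC)C[C@@H](O[Si](C)(C)C(C)(C)C)C/C(C)=C\CO[Si](C)(C)C(C)(C)C | intermediate
17 | C13 1,3-dioxolane of 16, (1S,3Z,6S,8Z) in target numbering | CC(=C)[C@H](CC1(CC(=O)SCC)OCCO1)C/C=C(\C(=O)OC)C[C@@H](O[Si](C)(C)C(C)(C)C)C/C(C)=C\CO[Si](C)(C)C(C)(C)C | intermediate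
18 | C11 aldehyde, (1S,3Z,6S,8Z): C13 dioxolane, silyl ethers at O6 and O10 | CC(=C)[C@H](CC1(CC=O)OCCO1)C/C=C(\C(=O)OC)C[C@@H](O[Si](C)(C)C(C)(C)C)C/C(C)=C\CO[Si](C)(C)C(C)(C)C | intermediate
19 | C11 aldehyde with free C10 allylic alcohol, (1S,3Z,6S,8Z) | CC(=C)[C@H](CC1(CC=O)OCCO1)C/C=C(\C(=O)OC)C[C@@H](O[Si](C)(C)C(C)(C)C)C/C(C)=C\CO | intermediate
20 | open-chain dialdehyde, (1S,3Z,6S,8Z): C10 (Z)-enal and C11 aldehyde | CC(=C)[C@H](CC1(CC=O)OCCO1)C/C=C(\C(=O)OC)C[C@@H](O[Si](C)(C)C(C)(C)C)C/C(C)=C\C=O | intermediate
21 | macrocyclic α'-hydroxy enone, (1S,3Z,6S,8Z,11R): C10 ketone, C11 hydroxyl, C8=C9 alkene | C=C(C)[C@H]1C/C=C(\C(=O)OC)C[C@@H](O[Si](C)(C)C(C)(C)C)C/C(C)=C\C(=O)[C@H](O)CC2(OCCO2)C1 | intermediate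
22 | protected macrocyclic oxolan-3-one, (1S,3Z,6R,8R,11R): O6 silyl ether, C13 dioxolane | C=C(C)[C@H]1C/C=C(\C(=O)OC)C[C@@H](O[Si](C)(C)C(C)(C)C)C[C@]2(C)CC(=O)[C@@H](CC3(OCCO3)C1)O2 | intermediate
23 | 6-hydroxy precursor, (1S,3Z,6R,8R,11R): target with C6 carbinol | C=C(C)[C@H]1C/C=C(\C(=O)OC)C[C@@H](O)C[C@]2(C)CC(=O)[C@@H](CC(=O)C1)O2 | intermediate
24 | target, (1S,3Z,8R,11R) | C=C(C)[C@H]1C/C=C(\C(=O)OC)CC(=O)C[C@]2(C)CC(=O)[C@@H](CC(=O)C1)O2 | target

**Step count and risks**

Total step count: 16. Longest linear sequence: 14 steps (steps 3–7, then 8–16).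

Steps most likely to fail:

Step 14. Ring closure may lose to oligomerisation, the enal-derived intermediate may be diverted into β-protonation (redox) pathways, and the stereochemical relay may erode through retro-oxa-Michael opening or Z/E isomerisation of the enone. The fallback uses known chemistry and sets out from dialdehyde 20. Low-valent titanium pinacol macrocyclisation (TiCl3(DME)1.5, Zn(Cu) couple, DME, high dilution) should give the macrocyclic 1,2-diol F1 as a mixture at C10 and C11. Chemoselective MnO2 oxidation of the allylic C10 carbinol should give hydroxy enone 21 together with its C11 epimer F2, which is separated. Acid-catalysed 5-endo oxa-Michael closure of 21 (camphorsulfonic acid, CH2Cl2, 0 °C) then returns to the route at 22.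

Step 8. Z-selectivity may be lost with the α-branched phosphonate, and the carboxylate may slow the olefination. The fallback sets out from aldehyde acid 4, chloride 11 and phosphonate 12. Bromination of 12 (NaH, then Br2) gives methyl bromo[bis(2,2,2-trifluoroethoxy)phosphoryl]acetate F3, whose olefination with 4 should give the (E)-α-bromoacrylate F4 with CO2Me already cis to C2. Chloride 11 is converted into the iodide F5 (NaI, acetone) and then into the alkylzinc iodide F6 (Zn, LiCl, THF). Negishi coupling of F4 with excess F6 (Pd(PPh3)4, THF) proceeds with retention at the alkene and returns to the route at 14.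

Step 7. The SN2 reaction at the β-branched chloride may be sluggish, and the trifluoroethyl phosphonate anion may degrade (transesterification, P–O cleavage) on heating. The fallback sets out from chloride 11. The more robust sodium salt of trimethyl phosphonoacetate is alkylated (NaI, DMF, 80 °C) to give the dimethyl phosphonate F7. The ester groups on phosphorus are then exchanged: Me3SiBr/pyridine gives the bis(trimethylsilyl) phosphonate F8 (McKenna reaction), oxalyl chloride with catalytic DMF gives the phosphonic dichloride F9, and CF3CH2OH/Et3N returns to the route at 13.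

Further compounds
F1 | step 14 | macrocyclic 10,11-diol, (1S,3Z,6S,8Z,11R), mixture at C10 | C=C(C)[C@H]1C/C=C(\C(=O)OC)C[C@@H](O[Si](C)(C)C(C)(C)C)C/C(C)=C\C(O)[C@H](O)CC2(OCCO2)C1
F2 | step 14 | C11 epimer of 21, (1S,3Z,6S,8Z,11S) | C=C(C)[C@H]1C/C=C(\C(=O)OC)C[C@@H](O[Si](C)(C)C(C)(C)C)C/C(C)=C\C(=O)[C@@H](O)CC2(OCCO2)C1
F3 | step 8 | methyl bromo[bis(2,2,2-trifluoroethoxy)phosphoryl]acetate | COC(=O)C(Br)P(=O)(OCC(F)(F)F)OCC(F)(F)F
F4 | step 8 | (3S,5E)-6-bromo-7-methoxy-7-oxo-3-(prop-1-en-2-yl)hept-5-enoic acid | CC(=C)[C@H](CC(=O)O)C/C=C(\C(=O)OC)Br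
F5 | step 8 | (2S,4Z)-2,6-bis[(tert-butyldimethylsilyl)oxy]-1-iodo-4-methylhex-4-ene | IC[C@@H](O[Si](C)(C)C(C)(C)C)C/C(C)=C\CO[Si](C)(C)C(C)(C)C
F6 | step 8 | {(2S,4Z)-2,6-bis[(tert-butyldimethylsilyl)oxy]-4-methylhex-4-en-1-yl}zinc iodide | I[Zn]C[C@@H](O[Si](C)(C)C(C)(C)C)C/C(C)=C\CO[Si](C)(C)C(C)(C)C
F7 | step 7 | methyl (4S,6Z)-4,8-bis[(tert-butyldimethylsilyl)oxy]-2-(dimethoxyphosphoryl)-6-methyloct-6-enoate | COC(=O)C(C[C@@H](O[Si](C)(C)C(C)(C)C)C/C(C)=C\CO[Si](C)(C)C(C)(C)C)P(=O)(OC)OC
F8 | step 7 | bis(trimethylsilyl) phosphonate analogue of F7 | COC(=O)C(C[C@@H](O[Si](C)(C)C(C)(C)C)C/C(C)=C\CO[Si](C)(C)C(C)(C)C)P(=O)(O[Si](C)(C)C)O[Si](C)(C)C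
F9 | step 7 | phosphonic dichloride analogue of F7 | COC(=O)C(C[C@@H](O[Si](C)(C)C(C)(C)C)C/C(C)=C\CO[Si](C)(C)C(C)(C)C)P(=O)(Cl)Cl
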